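## Structural features

The target is a 2,2-dimethyl-2H-chromene. Its benzene ring (ring A) is fully substituted and is fused through C4a and C8a to a dimethylpyran, with O1 on C8a and the C3=C4 double bond conjugated to ring A. Ring A carries hydroxyls at C5 and C7, a 3-hydroxybenzoyl group (ring B) at C6 between them, and a 3-methylbut-2-enyl (prenyl) chain at C8 beside the pyran oxygen. There is no stereocentre and no alkene geometry to set, so no stereocentres stand next to each other; the problem is purely one of regiochemistry on a hexasubstituted benzene. The fragile parts are the prenyl and chromene alkenes, which under acid cyclise onto the flanking phenols, the easily oxidised and over-alkylated phloroglucinol core, and the aryl ketone wedged between two hydrogen-bonded hydroxyls. The real difficulty is to place the aroyl group on the most hindered ring A carbon, between two oxygens, and to tell three ring A oxygens apart so that only the one para to the ketone becomes O1. The key step exploits the ortho relationship of the acyl carbon C6 and the hydroxyl carbon C7: an ortho-hydroxyaryl ketone is what a C6–C7 aryne leaves after inserting into the C–O bond of a carboxylic acid, and the oxygen on C5 provides the bias that sends oxygen to C7 and carbon to C6.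

## Logic of the disconnections

24 to 23. The acyl C–O bond of the ring B ester is cut. Ring B oxygen has to stay masked while a ring A oxygen is alkylated, and an aryl ester comes off with carbonate in methanol without touching either alkene. The gain is that the last step is a mild, non-acidic unmasking. The demand is only that the methanolysis be run without air on a polyphenol.

23 to 21 and on to 20 plus 4. The pyran is cut at C4–C4a (a sigmatropic bond) and at O1–C2 (an ether bond). The oxygen that is alkylated becomes O1, so the fusion regiochemistry is decided by an O-alkylation rather than by a C–C bond formation, and C4a is the only unsubstituted ring A carbon. The gain is a five-carbon loss back to 20 and 4. The demand is that alkylation picks the para hydroxyl of 20 over two chelated ones, and that the thermal cascade tolerates free phenols and the prenyl chain.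

20 to 19. Two acetal C–O bonds are cut. The acetals are needed earlier as lithiation directors and as the regiocontrol element of the aryne, and they are removed before the pyran exists. The demand is acid mild enough to spare the prenyl group and the ring B ester.

19 to 14 plus 16 (through 17 and 18). The C6–C(=O) and C7–O bonds (chromene numbering) are cut together. This removes the ketone, ring B and one hydroxyl in a single operation and leaves a carbonyl-free pentasubstituted benzene, 14. It also avoids electrophilic acylation at a carbon between two oxygens. The demand is regiocontrol on an unsymmetrical aryne, and acyl transfer that is faster than protonation of the aryl anion.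

16 to 15. The ester C–O bond is cut. One acylation of a commercial hydroxy acid supplies the whole ring B unit. The demand is acylation on the phenol oxygen without a persistent mixed anhydride.

14 to 12 (through 13), to 8 (through 9, 10, 11), to 7. The S–O, C–Si and carbamate C–O bonds are cut in turn. One phenol oxygen first directs lithiation to its free ortho carbon as a carbamate and then becomes the leaving group of the aryne precursor. The gain is that 7 carries no silicon and no sulfonate. The demand is metalation at the carbon between carbamate and acetal, and removal of a carbamate that has two ortho neighbours.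

7 to 5 (through 6) and on to 2 plus 4. The ring–CH2 bond of the prenyl group (a sigmatropic bond) and the ether C–O bond are cut. Direct C-prenylation of a phloroglucinol is unselective, whereas the shift from oxygen delivers exactly one prenyl group ortho to the oxygen that carried it, and the two ortho carbons of 2 are equivalent. The demand is that hydrogenation stops at the alkene and that the tertiary ether is never exposed to acid.

4 to 3. The ester C–O bond of the propargylic ester is cut. A single acylation turns a commodity alkynol into the activated five-carbon unit, and one batch of 4 serves both the prenyl chain and the pyran ring. The demand is that the tertiary propargylic ester, which ionises and hydrolyses easily, is made cold, isolated quickly and stored dry.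

2 to 1. Two acetal C–O bonds are cut. The gain is a symmetric commodity triphenol. The demand is only that the bis-ether can be separated from its mono and tris congeners.

## Other disconnections considered

Alternative 1: The pyran is cut at C4a–C4, C8a–O1 and O1–C2. In the forward sense, CsF would release from 14 the same aryne 17 that the chosen plan uses, now mapped so that its two aryne carbons become C4a and C8a. The carbonyl oxygen of 3-methylbut-2-enal A2 would add to the carbon next to the prenyl group in a formal [2+2] addition, and the benzoxete would open to an ortho-quinone methide and close by oxa-6π electrocyclisation to 5,7-bis(methoxymethoxy)-2,2-dimethyl-8-(3-methylbut-2-enyl)-2H-chromene A1.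

- In its favour: three bonds and the ring form in one step from a compound the chosen route already makes. The same acetal beside the aryne steers oxygen to C8a, so regiocontrol is equal to that of the chosen plan.
- Against it here: an aldehyde oxygen is a weak nucleophile towards an aryne, so ene reactions with the allylic hydrogens of A2 or of the prenyl chain could compete. The aroyl group would still have to be added by lithiating A1 between its two acetals and acylating with N-methoxy-N-methyl-3-(methoxymethoxy)benzamide A3, a hindered C–C bond formation. Three acetals would then have to be removed by acid at the very end, with the chromene alkene and a prenyl group beside a free hydroxyl both present.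
- Comparison: on step count this alternative is the better one, about three steps from 14 against five. The chosen plan is the better one in where it uses acid (before the pyran exists) and in making the hindered aryl–carbonyl bond intramolecularly.

Alternative 2: Both bonds to the ketone carbon are cut, C6–C(=O) and C(=O)–C1 of ring B. The forward step would be a three-component carbonylative Suzuki coupling. 6-Iodo-5,7-bis(methoxymethoxy)-2,2-dimethyl-8-(3-methylbut-2-enyl)-2H-chromene A4, [3-(methoxymethoxy)phenyl]boronic acid A5 and carbon monoxide A6 would be joined under Pd(OAc)2 with a bulky N-heterocyclic carbene ligand. The product would be [5,7-bis(methoxymethoxy)-2,2-dimethyl-8-(3-methylbut-2-enyl)-2H-chromen-6-yl][3-(methoxymethoxy)phenyl]methanone A7, the same ketone that acylation of A1 with A3 would give.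

- In its favour: it is convergent and needs no organolithium at the acylation stage. Bulky carbene ligands on palladium are the known answer to aryl iodides with two ortho substituents. Ring B is as freely variable as in the chosen plan, so the two are equal on modularity.
- Against it here: A4 needs A1 first and then a site-specific iodination, which would have to go through lithiation because electrophilic iodine would attack the alkenes. The acyl–palladium intermediate, flanked by two alkoxy groups, would transmetalate slowly, leaving room for direct biaryl coupling and loss of iodine. A toxic gas is involved, and the same three-acetal acid deprotection ends the route.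
- Comparison: mechanistically it is the gentler ketone synthesis. It builds no C–O bond, however, so every ring A oxygen must already be present and protected. The sequence is at least as long as the chosen one.

Alternative 3: Ring A itself is cut between the aroyl-bearing carbon and the neighbouring C–OH carbon. In the forward sense, Mg(OCH3)2 in methanol would open 4-hydroxy-6-{2-[3-(methoxymethoxy)phenyl]-2-oxoethyl}-3-(3-methylbut-2-enyl)-2H-pyran-2-one A8 to methyl 7-[3-(methoxymethoxy)phenyl]-2-(3-methylbut-2-enyl)-3,5,7-trioxoheptanoate A9. The carbanion between its 5- and 7-ketones would then attack the ester in a Claisen condensation and aromatise to [3-(methoxymethoxy)phenyl][2,4,6-trihydroxy-3-(3-methylbut-2-enyl)phenyl]methanone A10.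

- In its favour: ring A would arrive with all three oxygens, the prenyl group and the aroyl group in place. There is no aromatic regiochemistry and no ring A protecting group, and no aryne, triflate or cryogenic lithiation is needed, which is a real advantage in operational terms. A10 differs from 20 only in the ring B protecting group and would join the same end game.
- Against it here: the polyketone chain has other ways to cyclise (aldol closure to a resorcylate, or reclosure to a pyrone). The prenyl-bearing ester carbon is hindered and acidic. A8 itself needs a multistep synthesis with an O- versus C-prenylation problem. The ring B acetal would have to be removed by acid after the pyran is built, or else ring B would be free during the O-alkylation.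
- Comparison: structurally it is the most direct route to the acylphloroglucinol, and equal to the chosen plan from that point on. The chosen plan is the better one in regiochemical certainty, because the aryne bias is built into the substrate whereas the cyclisation mode of A9 is a matter of conditions. Step economy would be comparable at best.

Key step: step 9

Remarks on the chemistry:
- Silyl triflate 14 and insertion product 19 map atom for atom onto the target. The triflate sits on the carbon next to the prenyl group, silicon on the carbon next to an acetal, and the acyl group ends on the former silicon carbon.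
- Design choices on the precursor side: the prenyl group is installed before silicon; the directing group is an N-isopropyl carbamate with transient N-silylation, because it can be removed by elimination despite two ortho substituents; ring B is masked as a pivalate so that it survives acid and stays blocked during O-alkylation.
- The transient N-silyl group is taken to be trimethylsilyl, which should fall off on neutral aqueous work-up.
- Trifluoroacetate 4 is taken to be isolable by distillation and storable cold under argon; it is made once and serves both etherifications.

## Steps

Step 1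
Reactants: 1 phloroglucinol
Product: 2 3,5-bis(methoxymethoxy)phenol
Conditions: MOMCl (2.0 equiv), i-Pr2NEt, CH2Cl2/DMF, 0 °C to rt
Reagents that add atoms: chloromethyl methyl ether, COCCl
Why: Williamson-type O-alkylation with an α-chloro ether; two equivalents should give a statistical mixture from which the bis-acetal is separated by chromatography.

Step 2
Reactants: 3 2-methylbut-3-yn-2-ol
Product: 4 2-methylbut-3-yn-2-yl trifluoroacetate
Conditions: (CF3CO)2O, DBU, MeCN, −5 to 0 °C; cold aq wash, pentane extraction, distillation; stored cold under argon
Reagents that add atoms: trifluoroacetic anhydride, O=C(OC(=O)C(F)(F)F)C(F)(F)F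
Why: O-acylation of the tertiary propargylic alcohol by the anhydride under amine base (esterification); the low temperature and the quick cold work-up are chosen because the tertiary propargylic ester ionises and hydrolyses easily.

Step 3
Reactants: 2 3,5-bis(methoxymethoxy)phenol; 4 2-methylbut-3-yn-2-yl trifluoroacetate
Product: 5 1,3-bis(methoxymethoxy)-5-[(2-methylbut-3-yn-2-yl)oxy]benzene
Conditions: 4 (1.3 equiv), DBU, CuCl2·2H2O (cat.), MeCN, −5 to 0 °C
Reagents that add atoms: none
Why: Copper-catalysed propargylic etherification of the phenoxide with the tertiary propargylic ester should give the tertiary aryl propargyl ether at a temperature far below that of any sigmatropic shift and under base, which the acetals tolerate.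

Step 4
Reactants: 5 1,3-bis(methoxymethoxy)-5-[(2-methylbut-3-yn-2-yl)oxy]benzene
Product: 7 3,5-bis(methoxymethoxy)-2-(3-methylbut-2-enyl)phenol, via 1,1-dimethylallyl aryl ether 6 (not isolated)
Conditions: H2 (1 atm), Pd/CaCO3 poisoned with Pb(OAc)2 (Lindlar type), quinoline, toluene, rt; filter; then 110 °C
Reagents that add atoms: none
Why: Lindlar semi-hydrogenation should stop at the terminal alkene, and the aromatic Claisen rearrangement of the 1,1-dimethylallyl ether then moves the chain to either of two equivalent ortho carbons as a prenyl group; the quinoline left in solution keeps the medium basic and suppresses ionisation of the tertiary ether.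

Step 5
Reactants: 7 3,5-bis(methoxymethoxy)-2-(3-methylbut-2-enyl)phenol
Product: 8 3,5-bis(methoxymethoxy)-2-(3-methylbut-2-enyl)phenyl N-isopropylcarbamate
Conditions: i-PrNCO, Et3N (cat.), CH2Cl2, rt
Reagents that add atoms: isopropyl isocyanate, CC(C)N=C=O
Why: Base-catalysed addition of the phenol to the isocyanate (carbamoylation) under neutral conditions that leave acetals and alkene untouched.

Step 6
Reactants: 8 3,5-bis(methoxymethoxy)-2-(3-methylbut-2-enyl)phenyl N-isopropylcarbamate
Product: 12 3,5-bis(methoxymethoxy)-2-(3-methylbut-2-enyl)-6-(trimethylsilyl)phenyl N-isopropylcarbamate, via N-silyl carbamate 9 (not isolated), via aryllithium 10 (not isolated), via N,C-bis(trimethylsilyl) carbamate 11 (not isolated)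
Conditions: TMSOTf, TMEDA, Et2O, 0 °C to rt; n-BuLi (2.2 equiv), TMEDA, −78 °C; TMSCl, −78 °C to rt; aq NH4Cl
Reagents that add atoms: chlorotrimethylsilane, C[Si](C)(C)Cl
Why: Directed ortho-metalation: transient N-silylation masks the N–H, the carbamate (the strongest director present) and the neighbouring acetal together acidify the one C–H between them, and the aryllithium is silylated on carbon; the neutral aqueous work-up should cleave only the N–Si bond.

Step 7
Reactants: 12 3,5-bis(methoxymethoxy)-2-(3-methylbut-2-enyl)-6-(trimethylsilyl)phenyl N-isopropylcarbamate
Product: 14 3,5-bis(methoxymethoxy)-2-(3-methylbut-2-enyl)-6-(trimethylsilyl)phenyl trifluoromethanesulfonate, via silylphenol 13 (not isolated)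
Conditions: DBU, Et2NH, MeCN, 40 °C; then PhNTf2, rt to 40 °C
Reagents that add atoms: N-phenylbis(trifluoromethanesulfonimide), O=S(=O)(N(c1ccccc1)S(=O)(=O)C(F)(F)F)C(F)(F)F
Why: E1cB cleavage of the secondary carbamate (DBU removes the N–H, isopropyl isocyanate is expelled and trapped by Et2NH as a urea) needs no nucleophile at the shielded carbonyl, so two ortho substituents should not stop it; the phenoxide is then O-sulfonylated in the same flask.

Step 8
Reactants: 15 3-hydroxybenzoic acid
Product: 16 3-(pivaloyloxy)benzoic acid
Conditions: PivCl, aq NaOH (2 M), 0 °C to rt; then HCl to pH 2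
Reagents that add atoms: pivaloyl chloride, CC(C)(C)C(Cl)=O
Why: Schotten–Baumann acylation of the phenoxide of the dianion; any mixed anhydride is hydrolysed in the aqueous base, so acidification should return the free acid with the phenol esterified.

Step 9
Reactants: 14 3,5-bis(methoxymethoxy)-2-(3-methylbut-2-enyl)-6-(trimethylsilyl)phenyl trifluoromethanesulfonate; 16 3-(pivaloyloxy)benzoic acid
Product: 19 3-[2-hydroxy-4,6-bis(methoxymethoxy)-3-(3-methylbut-2-enyl)benzoyl]phenyl pivalate, via aryne 17 (not isolated), via aryl cesium ester adduct 18 (not isolated)
Conditions: 16 (1.5 equiv), CsF (5 equiv), THF, 125 °C, sealed tube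
Reagents that add atoms: none
Why: Fluoride attacks silicon of 14 and triflate leaves, giving aryne 17 by the usual 1,2-elimination of an ortho-silylaryl triflate, while CsF also turns 16 into its cesium carboxylate. The carboxylate oxygen adds to the aryne carbon next to the prenyl group, because the acetal oxygen on the other flank distorts the aryne and stabilises negative charge inductively on the carbon beside it; the new C–O bond therefore forms at future C7 and the carbanion of 18 sits at future C6. That carbanion attacks the carbonyl of the ester just formed through a four-centre transition state, and collapse of the adduct gives the ortho-acylphenoxide (an anionic Fries-type 1,3 shift of acyl from oxygen to carbon), protonated on work-up to 19. The closest known reaction type is the fluoride-induced insertion of arynes into the C–O bond of carboxylic acids to give ortho-hydroxyaryl ketones, applied here to a more heavily substituted aryne. No ring is closed and no stereocentre is formed. Regiochemistry is secured by the acetal oxygen beside the aryne, which the weak steric preference of the prenyl group on the other side should not override. Acyl capture over protonation of 18 is secured by an aprotic solvent without acidic C–H bonds, excess CsF to bind HF, and a temperature high enough for the strained four-centre shift. The carboxylate is kept in excess so that it intercepts the aryne ahead of the product phenoxide or the prenyl alkene of a second molecule (ene reaction); acetals, pivalate and prenyl group are expected to be inert to CsF in THF.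

Step 10
Reactants: 19 3-[2-hydroxy-4,6-bis(methoxymethoxy)-3-(3-methylbut-2-enyl)benzoyl]phenyl pivalate
Product: 20 3-[2,4,6-trihydroxy-3-(3-methylbut-2-enyl)benzoyl]phenyl pivalate
Conditions: HCl (ca. 1 M in MeOH), rt to 40 °C
Reagents that add atoms: none
Why: Acid-catalysed acetal methanolysis (transacetalisation to dimethoxymethane); dilute acid near room temperature is chosen because protonation of the trisubstituted alkene, the entry to chroman formation, needs stronger acid, and the hindered aryl pivalate should not transesterify under these conditions.

Step 11
Reactants: 20 3-[2,4,6-trihydroxy-3-(3-methylbut-2-enyl)benzoyl]phenyl pivalate; 4 2-methylbut-3-yn-2-yl trifluoroacetate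
Product: 21 3-{2,6-dihydroxy-4-[(2-methylbut-3-yn-2-yl)oxy]-3-(3-methylbut-2-enyl)benzoyl}phenyl pivalate
Conditions: 4 (1.1 equiv), DBU (1.1 equiv), CuCl2·2H2O (cat.), MeCN, −5 to 0 °C
Reagents that add atoms: none
Why: The same copper-catalysed propargylic etherification as in step 3; with about one equivalent of base only the para hydroxyl is ionised and alkylated, since it is a vinylogous acid and the one phenol not hydrogen-bonded to the ketone, while the ring B oxygen is blocked as the pivalate.

Step 12
Reactants: 21 3-{2,6-dihydroxy-4-[(2-methylbut-3-yn-2-yl)oxy]-3-(3-methylbut-2-enyl)benzoyl}phenyl pivalate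
Product: 23 3-[5,7-dihydroxy-2,2-dimethyl-8-(3-methylbut-2-enyl)-2H-chromene-6-carbonyl]phenyl pivalate, via allenylphenol 22 (not isolated)
Conditions: o-xylene, 140 °C
Reagents that add atoms: none
Why: Aromatic propargyl Claisen rearrangement to the only free ortho carbon, tautomerisation to 22, 1,5-hydrogen shift to an ortho-quinone methide and oxa-6π electrocyclisation should close the pyran; the oxygen alkylated in step 11 becomes O1, so the ring fusion cannot go the other way.

Step 13
Reactants: 23 3-[5,7-dihydroxy-2,2-dimethyl-8-(3-methylbut-2-enyl)-2H-chromene-6-carbonyl]phenyl pivalate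
Product: 24 (5,7-dihydroxy-2,2-dimethyl-8-(3-methylbut-2-enyl)-2H-chromen-6-yl)(3-hydroxyphenyl)methanone
Conditions: K2CO3, MeOH (degassed), rt to 40 °C; aq NH4Cl
Reagents that add atoms: none
Why: Base-mediated methanolysis (transesterification) of an aryl ester, made easy by the phenoxide leaving group; the conditions are harmless to the chromene and prenyl alkenes, and the work-up is kept near neutral.

## Compound list

1 | phloroglucinol | Oc1cc(O)cc(O)c1 | starting material
2 | 3,5-bis(methoxymethoxy)phenol | COCOc1cc(O)cc(OCOC)c1 | intermediate
3 | 2-methylbut-3-yn-2-ol | CC(C)(O)C#C | starting material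
4 | 2-methylbut-3-yn-2-yl trifluoroacetate | CC(C)(OC(=O)C(F)(F)F)C#C | intermediate
5 | 1,3-bis(methoxymethoxy)-5-[(2-methylbut-3-yn-2-yl)oxy]benzene | COCOc1cc(OCOC)cc(OC(C)(C)C#C)c1 | intermediate
6 | 1,3-bis(methoxymethoxy)-5-[(2-methylbut-3-en-2-yl)oxy]benzene | COCOc1cc(OCOC)cc(OC(C)(C)C=C)c1 | intermediate
7 | 3,5-bis(methoxymethoxy)-2-(3-methylbut-2-enyl)phenol | COCOc1cc(O)c(CC=C(C)C)c(OCOC)c1 | intermediate
8 | 3,5-bis(methoxymethoxy)-2-(3-methylbut-2-enyl)phenyl N-isopropylcarbamate | COCOc1cc(OC(=O)NC(C)C)c(CC=C(C)C)c(OCOC)c1 | intermediate
9 | 3,5-bis(methoxymethoxy)-2-(3-methylbut-2-enyl)phenyl N-isopropyl-N-(trimethylsilyl)carbamate | COCOc1cc(OC(=O)N(C(C)C)[Si](C)(C)C)c(CC=C(C)C)c(OCOC)c1 | intermediate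
10 | 6-lithio-3,5-bis(methoxymethoxy)-2-(3-methylbut-2-enyl)phenyl N-isopropyl-N-(trimethylsilyl)carbamate | COCOc1c([Li])c(OC(=O)N(C(C)C)[Si](C)(C)C)c(CC=C(C)C)c(OCOC)c1 | intermediate
11 | 3,5-bis(methoxymethoxy)-2-(3-methylbut-2-enyl)-6-(trimethylsilyl)phenyl N-isopropyl-N-(trimethylsilyl)carbamate | COCOc1c([Si](C)(C)C)c(OC(=O)N(C(C)C)[Si](C)(C)C)c(CC=C(C)C)c(OCOC)c1 | intermediate
12 | 3,5-bis(methoxymethoxy)-2-(3-methylbut-2-enyl)-6-(trimethylsilyl)phenyl N-isopropylcarbamate | COCOc1c([Si](C)(C)C)c(OC(=O)NC(C)C)c(CC=C(C)C)c(OCOC)c1 | intermediate
13 | 3,5-bis(methoxymethoxy)-2-(3-methylbut-2-enyl)-6-(trimethylsilyl)phenol | COCOc1c([Si](C)(C)C)c(O)c(CC=C(C)C)c(OCOC)c1 | intermediate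
14 | 3,5-bis(methoxymethoxy)-2-(3-methylbut-2-enyl)-6-(trimethylsilyl)phenyl trifluoromethanesulfonate | COCOc1cc(OCOC)c([Si](C)(C)C)c(OS(=O)(=O)C(F)(F)F)c1CC=C(C)C | intermediate
15 | 3-hydroxybenzoic acid | O=C(O)c1cccc(O)c1 | starting material
16 | 3-(pivaloyloxy)benzoic acid | CC(C)(C)C(=O)Oc1cccc(C(=O)O)c1 | intermediate
17 | 3,5-bis(methoxymethoxy)-6-(3-methylbut-2-enyl)benzyne (1,2-didehydrobenzene) | COCOC1=CC(OCOC)=C(CC=C(C)C)C#C1 | intermediate
18 | 2-cesio-3,5-bis(methoxymethoxy)-6-(3-methylbut-2-enyl)phenyl 3-(pivaloyloxy)benzoate | COCOc1cc(OCOC)c([Cs])c(OC(=O)c2cccc(OC(=O)C(C)(C)C)c2)c1CC=C(C)C | intermediate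
19 | 3-[2-hydroxy-4,6-bis(methoxymethoxy)-3-(3-methylbut-2-enyl)benzoyl]phenyl pivalate | CC(C)=CCc1c(O)c(C(=O)c2cccc(OC(=O)C(C)(C)C)c2)c(OCOC)cc1OCOC | intermediate
20 | 3-[2,4,6-trihydroxy-3-(3-methylbut-2-enyl)benzoyl]phenyl pivalate | CC(C)=CCc1c(O)cc(O)c(C(=O)c2cccc(OC(=O)C(C)(C)C)c2)c1O | intermediate
21 | 3-{2,6-dihydroxy-4-[(2-methylbut-3-yn-2-yl)oxy]-3-(3-methylbut-2-enyl)benzoyl}phenyl pivalate | CC(C)=CCc1c(OC(C)(C)C#C)cc(O)c(C(=O)c2cccc(OC(=O)C(C)(C)C)c2)c1O | intermediate
22 | 3-[2,4,6-trihydroxy-3-(3-methylbut-2-enyl)-5-(3-methylbuta-1,2-dienyl)benzoyl]phenyl pivalate | CC(C)=CCc1c(O)c(C=C=C(C)C)c(O)c(C(=O)c2cccc(OC(=O)C(C)(C)C)c2)c1O | intermediate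
23 | 3-[5,7-dihydroxy-2,2-dimethyl-8-(3-methylbut-2-enyl)-2H-chromene-6-carbonyl]phenyl pivalate | CC(C)=CCc1c(O)c(C(=O)c2cccc(OC(=O)C(C)(C)C)c2)c(O)c2c1OC(C)(C)C=C2 | intermediate
24 | (5,7-dihydroxy-2,2-dimethyl-8-(3-methylbut-2-enyl)-2H-chromen-6-yl)(3-hydroxyphenyl)methanone | CC(C)=CCc1c(O)c(C(=O)c2cccc(O)c2)c(O)c2c1OC(C)(C)C=C2 | target

## Step count and least certain steps

Total step count: 13, including the one-step preparations of 4 and 16. Longest linear sequence: 11 steps from 1 (steps 1, 3 to 7 and 9 to 13).

Step 9 (key step). Three things are most likely to go wrong:
- The aryl anion is protonated before acyl transfer, which stops the sequence at the simple aryl ester. The anion is stabilised by two flanking oxygens and the four-centre shift is strained.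
- The aryne is consumed by the product phenoxide or by an ene reaction with a prenyl alkene.
- The pivaloyl group migrates under hot fluoride.

The fallback makes the same ketone by acylating a carbanion instead of an aryne. It sets out from 8, which is N-silylated and lithiated exactly as in step 6 (through 9 and 10). The aryllithium would be added at −78 °C to 3-(chlorocarbonyl)phenyl pivalate F1, made from 16 with oxalyl chloride and catalytic DMF. Acylation should give 3,5-bis(methoxymethoxy)-2-(3-methylbut-2-enyl)-6-[3-(pivaloyloxy)benzoyl]phenyl N-isopropyl-N-(trimethylsilyl)carbamate F2. Aqueous work-up removes the N-silyl group and should give 3,5-bis(methoxymethoxy)-2-(3-methylbut-2-enyl)-6-[3-(pivaloyloxy)benzoyl]phenyl N-isopropylcarbamate F3. The carbamate would then be removed with DBU and Et2NH in MeCN, and the fallback comes back to the route at 19. This is directed ortho-metalation and acylation followed by E1cB decarbamoylation, all known chemistry, and it is no longer than the main line.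

Step 6. Metalation may stray to the carbon between the two acetals, or to the benzylic and allylic CH2 of the prenyl group, or the carbamoyl group may migrate to carbon on warming; two ring positions are each flanked by two oxygen directors. The fallback fixes the silicon position by halogen–metal exchange and sets out from 2.
- Ortho-bromination with NBS and catalytic i-Pr2NH in CH2Cl2 at low temperature would give 2-bromo-3,5-bis(methoxymethoxy)phenol F4.
- Etherification with 4 as in step 3 would give 2-bromo-1,5-bis(methoxymethoxy)-3-[(2-methylbut-3-yn-2-yl)oxy]benzene F5.
- Semi-hydrogenation as in step 4 would give 2-bromo-1,5-bis(methoxymethoxy)-3-[(2-methylbut-3-en-2-yl)oxy]benzene F6, which on heating can rearrange only to the one free ortho carbon, giving 2-bromo-3,5-bis(methoxymethoxy)-6-(3-methylbut-2-enyl)phenol F7.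
- Hexamethyldisilazane would give [2-bromo-3,5-bis(methoxymethoxy)-6-(3-methylbut-2-enyl)phenoxy]trimethylsilane F8.
- n-BuLi in THF at −78 °C would trigger bromine–lithium exchange and a retro-Brook shift of silicon from oxygen to carbon, giving the lithium salt of 13. Triflic anhydride would then give 14, where the fallback rejoins the route.

Step 4. Hydrogenation may run on to the saturated ether, which cannot rearrange, or the tertiary allyl ether may ionise and lose isoprene on heating, returning 2. The fallback avoids the alkyne altogether and sets out from 2. A Tsuji–Trost O-allylation with tert-butyl 2-methylbut-3-en-2-yl carbonate F9 (from 2-methylbut-3-en-2-ol and di-tert-butyl dicarbonate) and Pd(PPh3)4 in THF should give 6 directly through the more substituted terminus of the allyl–palladium intermediate. The route is rejoined at 6, which is heated to 7 as before.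

Step 11. Alkylation may go to a chelated hydroxyl, happen twice, or occur on carbon, because 20 offers three phenols on one ring and the para one is flanked by the prenyl group. The fallback builds the pyran without any O-alkylation and sets out from 20. Condensation with 3-methylbut-2-enal and ethylenediammonium diacetate in hot toluene (Knoevenagel-type attack of the free ring carbon, then oxa-6π electrocyclisation) would lead directly to 23, where the route is rejoined. Closure through the unchelated para oxygen is expected to be preferred, but an isomer closed through the chelated oxygen may have to be separated.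

## Further compounds

F1 | step 9 | 3-(chlorocarbonyl)phenyl pivalate | CC(C)(C)C(=O)Oc1cccc(C(Cl)=O)c1
F2 | step 9 | 3,5-bis(methoxymethoxy)-2-(3-methylbut-2-enyl)-6-[3-(pivaloyloxy)benzoyl]phenyl N-isopropyl-N-(trimethylsilyl)carbamate | CC(C)=CCc1c(OC(=O)N(C(C)C)[Si](C)(C)C)c(C(=O)c2cccc(OC(=O)C(C)(C)C)c2)c(OCOC)cc1OCOC
F3 | step 9 | 3,5-bis(methoxymethoxy)-2-(3-methylbut-2-enyl)-6-[3-(pivaloyloxy)benzoyl]phenyl N-isopropylcarbamate | CC(C)=CCc1c(OC(=O)NC(C)C)c(C(=O)c2cccc(OC(=O)C(C)(C)C)c2)c(OCOC)cc1OCOC
F4 | step 6 | 2-bromo-3,5-bis(methoxymethoxy)phenol | COCOc1cc(O)c(Br)c(OCOC)c1
F5 | step 6 | 2-bromo-1,5-bis(methoxymethoxy)-3-[(2-methylbut-3-yn-2-yl)oxy]benzene | COCOc1cc(OC(C)(C)C#C)c(Br)c(OCOC)c1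
F6 | step 6 | 2-bromo-1,5-bis(methoxymethoxy)-3-[(2-methylbut-3-en-2-yl)oxy]benzene | COCOc1cc(OC(C)(C)C=C)c(Br)c(OCOC)c1
F7 | step 6 | 2-bromo-3,5-bis(methoxymethoxy)-6-(3-methylbut-2-enyl)phenol | COCOc1cc(OCOC)c(CC=C(C)C)c(O)c1Br
F8 | step 6 | [2-bromo-3,5-bis(methoxymethoxy)-6-(3-methylbut-2-enyl)phenoxy]trimethylsilane | COCOc1cc(OCOC)c(CC=C(C)C)c(O[Si](C)(C)C)c1Br
F9 | step 4 | tert-butyl 2-methylbut-3-en-2-yl carbonate | C=CC(C)(C)OC(=O)OC(C)(C)C
F0 | step 11 | none | none
A1 | alternative 1 | 5,7-bis(methoxymethoxy)-2,2-dimethyl-8-(3-methylbut-2-enyl)-2H-chromene | CC(C)=CCc1c(OCOC)cc(OCOC)c2c1OC(C)(C)C=C2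
A2 | alternative 1 | 3-methylbut-2-enal | CC(C)=CC=O
A3 | alternative 1 | N-methoxy-N-methyl-3-(methoxymethoxy)benzamide | CON(C)C(=O)c1cccc(OCOC)c1
A4 | alternative 2 | 6-iodo-5,7-bis(methoxymethoxy)-2,2-dimethyl-8-(3-methylbut-2-enyl)-2H-chromene | CC(C)=CCc1c(OCOC)c(I)c(OCOC)c2c1OC(C)(C)C=C2
A5 | alternative 2 | [3-(methoxymethoxy)phenyl]boronic acid | COCOc1cccc(B(O)O)c1
A6 | alternative 2 | carbon monoxide | [C-]#[O+]
A7 | alternative 2 | [5,7-bis(methoxymethoxy)-2,2-dimethyl-8-(3-methylbut-2-enyl)-2H-chromen-6-yl][3-(methoxymethoxy)phenyl]methanone | CC(C)=CCc1c(OCOC)c(C(=O)c2cccc(OCOC)c2)c(OCOC)c2c1OC(C)(C)C=C2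
A8 | alternative 3 | 4-hydroxy-6-{2-[3-(methoxymethoxy)phenyl]-2-oxoethyl}-3-(3-methylbut-2-enyl)-2H-pyran-2-one | CC(C)=CCC1=C(O)C=C(CC(=O)c2cccc(OCOC)c2)OC1=O
A9 | alternative 3 | methyl 7-[3-(methoxymethoxy)phenyl]-2-(3-methylbut-2-enyl)-3,5,7-trioxoheptanoate | COC(=O)C(CC=C(C)C)C(=O)CC(=O)CC(=O)c1cccc(OCOC)c1
A10 | alternative 3 | [3-(methoxymethoxy)phenyl][2,4,6-trihydroxy-3-(3-methylbut-2-enyl)phenyl]methanone | CC(C)=CCc1c(O)cc(O)c(C(=O)c2cccc(OCOC)c2)c1O
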